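The ratio I carry through this flask is how many times faster left-handed substrate is used than right-handed substrate. The decision for the next run is whether 3.9 mM of racemization catalyst is worth charging, or whether exchange between the two hands stays too slow to count.

all flasks: left-handed substrate 0.30 M; right-handed substrate 0.30 M; impurity 2.3 mM

| flask | coupling partner | racemization catalyst | remark | time |
|---|---|---|---|---|
| zeta | 1.2 M | 1.9 mM | run made earlier |  |
| beta | 1.2 M | 7.8 mM | run made earlier |  |
| flask | 1.20 M | 3.9 mM |  | 3.0 h |

| run | time / h | left-handed product / % | right-handed product / % | left-handed substrate / % |
|---|---|---|---|---|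
| zeta | 0.667 | 7.7 | 2.9 | 43.1 |
| zeta | 1.33 | 12.2 | 4.3 | 38.6 |
| zeta | 2.00 | 18.1 | 6.1 | 32.5 |
| zeta | 2.50 | 20.1 | 7.7 | 29.0 |
| zeta | 3.00 | 24.2 | 10.4 | 27.6 |
| zeta | 4.00 | 27.6 | 13.4 | 22.6 |
| beta | 0.250 | 3.5 | 0.3 | 47.2 |
| beta | 0.500 | 6.0 | 3.5 | 44.2 |
| beta | 0.833 | 7.2 | 3.9 | 42.2 |
| beta | 1.33 | 12.0 | 4.2 | 37.7 |
| beta | 2.00 | 16.9 | 8.2 | 33.5 |
| beta | 4.00 | 30.5 | 13.4 | 25.0 |

(each reading ± 1 percentage point)

1. left-handed product and right-handed product together, in percent of the left-handed substrate and right-handed substrate charged together, at 3.0 h
2. excess of left-handed product over right-handed product in the product at 3.0 h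
3. whether the exchange between left-handed substrate and right-handed substrate keeps pace with the reaction: how far the product's excess at 3.0 h gets from its value without exchange to its value with instant exchange (above 80% keeps pace, below 20% hardly takes part, else lags behind)

- coupling partner is single-handed; left-handed substrate and right-handed substrate are mirror images of each other, charged as a racemate, each of them at the stated concentration
- an excess is the difference of the two amounts in percent of their sum
- an excess is below zero if the other one leads
- the handed part of coupling partner does not stay in what it makes, so the products of the two hands are mirror images too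

In zeta, left-handed substrate plus its product stands at 50.2% after 4.00 h, which is half of the charge, so no crossing shows beyond the scatter. Beta reaches 55.5%, so exchange shows there. Coupling partner at 1.20 M stands above both hands together, so I treat each hand as decaying on its own, exponentially (pseudo-first-order). Let P and Q be zeta's left-handed and right-handed product at 4.00 h, as fractions of the whole charge. Taking natural logarithms of what remains of each hand gives the selectivity factor s, a reading that carries the scatter of this one pair of values in zeta:

s = ln(1 − 2P) / ln(1 − 2Q) = 2.57

Let x be the logarithmic loss of right-handed substrate, scaled to 3.0 h at the same partner charge: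

x = 0.234

The used fractions of the two hands are then a = 45.2% and b = 20.9%. So my no-exchange reckoning gives:

yield, the mean of a and b = 33.1%
excess, (a − b)/(a + b) = 36.9%
excess with instant exchange, (s − 1)/(s + 1) = 44.0%

These two excesses lie 7.1 percentage points apart, and the catalyst decision hangs on that gap. I expect the flask near the no-exchange end, and I would leave the catalyst as planned.

The forecast says 34% yield and 39.5% excess, the excess above my no-exchange figure, and that exchange hardly takes part, calling it “slow against the reaction”.

The flask gives 33.7% yield and 38.4% excess, and exchange hardly takes part, getting 10% of the way.

    coupling partner + left-handed substrate → left-handed product (k = 0.190 M⁻¹ h⁻¹)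
    coupling partner + right-handed substrate → right-handed product (k = 0.0720 M⁻¹ h⁻¹)
    left-handed substrate + racemization catalyst ⇌ right-handed substrate + racemization catalyst, rate k3*[racemization catalyst]*[left-handed substrate] forward; the back reaction follows from the equilibrium constant (k = 61.0 M⁻¹ h⁻¹)
    2 racemization catalyst ⇌ resting dimer, settled at all times (K = 340 M⁻¹)
    racemization catalyst + impurity → spent catalyst A (k = 27000 M⁻¹ h⁻¹)
    racemization catalyst → spent catalyst B (k = 0.0540 h⁻¹)

So this flask behaves nearly as two separate hands, and its excess stands close to the computed no-exchange 37.6%. At 3.00 h in this flask, spent catalyst A holds 59.0% of the catalyst charged. Taken on what is left of each substrate in this flask, the ratio comes to 2.24, below the s read from zeta.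

With 2.0 M of coupling partner, I scale x with the partner charge to 0.390, and s then gives, reckoned without exchange, 47.8% yield at 32.4% excess. That neighbour computes to 49.0% and 34.2%.

All runs stem from a simulated flask from invented constants, noise included.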